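Of the charge of Za in Wednesday's flask, 22 percentage points is not yet in Zb at 300 min, and I keep my books on that open balance.

| flask | Za | temperature | remark | time |
|---|---|---|---|---|
| Wednesday's | 2.4 M | 90 °C | the very flask that is asked about, followed so far |  |
| Tuesday's | 1.2 M | 75 °C | run made earlier |  |
| flask | 2.4 M | 90 °C |  | 8.0 h |

| Wednesday's: time / min | Wednesday's: Zb / % | Tuesday's: time / min | Tuesday's: Zb / % |
|---|---|---|---|
| 80.0 | 67.0 | 15.0 | 7.3 |
| 150 | 75.7 | 40.0 | 18.8 |
| 240 | 77.1 | 50.0 | 23.1 |
| 300 | 78.0 | 80.0 | 32.8 |

(standard deviation of a reading: 0.5 percentage points)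

- removed Zb is counted in

- delta: change nothing and wait 15 h more
- zeta: at 8.0 h raise the temperature by 15 K, then wait 15 h
- alpha: at 8.0 h take out 90% of the Zb then present, then wait 15 h

- Zb, in percent of the Za first charged, at 8.0 h
- what to do for the largest gain in Zb; "none" if nothing gains more than 2 percentage points (delta / zeta / alpha / none)
- Zb present, with what was taken out counted in, in percent of the Za first charged, after delta
- Zb present, with what was taken out counted in, in percent of the Za first charged, after zeta

I book Za, the limiting reagent, in fractions of its charge. In Wednesday's flask the account stands at 67.0% in Zb by 80.0 min and at 75.7% by 150 min. The entries then shrink but do not stop: 2.3 points arrives between 150 min and 300 min, with a scatter of 0.5 points on each reading. So I call the unpaid part a shelf, of unknown form, and I judge that it still pays out. I read 0.0418 h⁻¹ as the shelf drain, the fraction of the shelf that passes into Zb per hour. It is a loose reading.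

Carried forward, the drain gives my own 80.6% in Zb at 8.0 h and 89.6% after waiting 15 h more. I assume that the drain does not depend on the Zb present, so I book removal at what waiting gains. Tuesday's flask is 15.0 K cooler. By the first-order measure at 80.0 min, Wednesday's flask runs 2.79 times as fast, a rough factor since the charges differ. Multiplying the drain by it gives 96.6%, so I choose heating.

The forecast differs. It gives 78.2% now, 78.5% after waiting and 77% after heating, and it chooses alpha. Its ground is this: “I take equilibrium as the likelier cause”.

The flask gives 79.0% at 8.0 h, 85.1% after waiting and 93.6% after heating. The gains are 6.1 points for waiting, 6.1 points for removal and 15 points for heating, so the best choice is zeta.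

    2 Za ⇌ Zc (K = 9.93 L mol⁻¹, k = 6.36 × 10⁻⁵ L mol⁻¹ s⁻¹, Ea = 91.0 kJ mol⁻¹, ΔH = −3.00 kJ mol⁻¹)
    Za → Zb (k = 4.26 × 10⁻⁴ s⁻¹, Ea = 106 kJ mol⁻¹)
    (constants at 90 °C)

In the flask at 8.0 h the shelf holds Zc, the open dimer, at 20.7% of the charge, and Za at 0.315%. With the passing of two Za into Zc taken away, both ways, the gain from heating falls from 15 points to 0 points. The return of Zc to two Za is a part of this: with that return struck out, the gain is 0 points. Started from 79.0%, the drain reckons 88.8% after waiting, against 85.1%, so it runs fast. For the same flask read at 30 h, the drain gives 91.6%. The computed flask holds 87.3% in Zb, with Zc at 12.5%.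

The data come from a simulation with constants of no real substance, and the scatter is random.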